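## Retrosynthetic overview

1. The target is 15-acetoxylabda-8(17),13E-dien-18-oic acid, (4R,5R,9S,10R). The strategy rests on ring A (C1 to C5, C10) and ring B (C5 to C10), with the exocyclic C8=C17 methylene and the equatorial C18 carboxyl on C4 (cis to H5, trans to the C10 methyl). Together these are the chair-chair fold of an all-E polyprenyl chain oxidised at its terminal E methyl.
2. Late stage: the C18 acid comes from the aldehyde, the alcohol and the silyl ether in turn. The C13=C14 alkene and the C15 acetate come from a C13 methyl ketone (Horner–Wadsworth–Emmons, reduction, acetylation). C3–H comes from C3–OH (Barton–McCombie).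
3. Key disconnection: C4–C5 and C9–C10 are made in one titanocene radical cascade of a (3S)-epoxide. Ring A closes first, ring B second, and the cascade ends with the C8=C17 alkene.
4. The chain fed to the cascade stops at C13 as a saturated ketone, because the C8 radical would consume any trisubstituted C13 alkene, allylic acetate or not, in a third 6-endo closure.
5. The epoxide is the only source of chirality. It comes from SeO2 oxidation and Sharpless epoxidation of (5E,9E)-farnesylacetone; its C3 oxygen relays to C4, C5, C9 and C10 and is then deleted.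

Key step: step 4

Assumption: (5E,9E)-farnesylacetone is bought as the single all-E isomer; labdane numbering (C1 to C20) is used for the open chain as well as for the rings.

## Route

Step 1
Reactants: 1 (5E,9E)-farnesylacetone, i.e. (5E,9E)-6,10,14-trimethylpentadeca-5,9,13-trien-2-one
Product: 3 (5E,9E,13E)-15-hydroxy-6,10,14-trimethylpentadeca-5,9,13-trien-2-one, via over-oxidised enal 2 (not isolated)
Conditions: SeO2 (0.1 equiv), salicylic acid (0.1 equiv), t-BuOOH (3 equiv), CH2Cl2, 0 °C to rt, stopped short of full conversion; crude, NaBH(OAc)3, THF, 40 °C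
Reagents that add atoms: tert-butyl hydroperoxide, CC(C)(C)OO (terminal oxygen source); selenium dioxide, O=[Se]=O (hands the oxygen to C18)
Why: Catalytic SeO2 allylic oxidation (ene reaction, then [2,3]-sigmatropic shift) should attack the most electron-rich and least hindered terminal isopropylidene group at the methyl trans to the chain, and NaBH(OAc)3 returns the enal portion to the alcohol by aldehyde-selective hydride reduction that leaves the methyl ketone alone.

Step 2
Reactants: 3 (5E,9E,13E)-15-hydroxy-6,10,14-trimethylpentadeca-5,9,13-trien-2-one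
Product: 4 (5E,9E)-12-[(2S,3S)-3-(hydroxymethyl)-3-methyloxiran-2-yl]-6,10-dimethyldodeca-5,9-dien-2-one
Conditions: Ti(OiPr)4 (10 mol %), L-(+)-diethyl tartrate (12 mol %), anhydrous t-BuOOH (2 equiv), 4 Å molecular sieves, CH2Cl2, −20 °C
Reagents that add atoms: tert-butyl hydroperoxide, CC(C)(C)OO
Why: In the Katsuki–Sharpless asymmetric epoxidation the peroxide is delivered within the titanium alkoxide of the allylic alcohol, so only the C3=C4 alkene reacts, and L-(+)-diethyl tartrate selects the face that gives the (2S,3S)-epoxy alcohol, i.e. 3S at the future C3.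

Step 3
Reactants: 4 (2S,3S)-epoxy alcohol
Product: 5 (5E,9E)-12-[(2S,3S)-3-(tert-butyldimethylsilyloxymethyl)-3-methyloxiran-2-yl]-6,10-dimethyldodeca-5,9-dien-2-one
Conditions: TBSCl, imidazole, CH2Cl2, 0 °C to rt
Reagents that add atoms: tert-butyldimethylsilyl chloride, CC(C)(C)[Si](C)(C)Cl
Why: Imidazole-promoted silylation of the primary hydroxyl is neutral enough for the epoxide and the ketone, touches no stereocentre, and removes the free OH that would otherwise bind titanium in step 4.

Step 4
Reactants: 5 epoxy silyl ether
Product: 7 3beta-hydroxy-18-(tert-butyldimethylsilyloxy)-14,15-dinorlabd-8(17)-en-13-one, via C3 trimethylsilyl ether 6 (not isolated)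
Conditions: Cp2TiCl2 (0.2 equiv), Mn dust (8 equiv), Me3SiCl (4 equiv), 2,4,6-collidine (7 equiv), dry deoxygenated THF, rt, slow addition of 5; aq. KHSO4 work-up; crude, citric acid, MeOH, rt
Reagents that add atoms: none
Why: Cp2TiCl (trivalent titanium), made in the flask from Cp2TiCl2 and Mn, transfers one electron to the epoxide and cleaves the C4–O bond to the tertiary C4 radical while the C3–O bond stays intact, which is the known titanocene-catalysed radical cyclization of epoxypolyprenes, saturated ketone-terminated chains included. Ring A closes by 6-endo-trig attack of C4 on C5 and ring B by 6-endo-trig attack of the tertiary C10 radical on C9, after which a second Cp2TiCl captures the tertiary C8 radical and beta-hydride elimination from C17 gives, under dry conditions, the exocyclic C8=C17 alkene. C3 keeps the 3S configuration of the epoxide, and its titanoxy group sits equatorial and so fixes the chair-chair fold, which puts the C6 chain equatorial on C5 (H5 alpha), closes ring B trans at C10 (methyl axial, beta) and puts the C11 chain equatorial on C9 (H9 alpha). C4 is planar at the radical stage and is set within that fold, the silyloxymethyl group taking the equatorial alpha site and the smaller methyl the axial site that faces the C10 methyl. The cascade must stop after two rings, and the substrate secures this because it has no alkene beyond C8=C9 (an allylic acetate alkene at C13 would be taken in a third 6-endo closure, as happens in the epoxides of geranyl and farnesyl acetate), while a saturated methyl ketone is neither reduced by Cp2TiCl nor a good acceptor for a hindered tertiary radical. Me3SiCl with collidine frees titanium from the C3 alkoxide as silyl ether 6, which citric acid in methanol cleaves without touching the primary TBS ether.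

Step 5
Reactants: 7 3beta-hydroxy bicyclic ketone
Product: 8 3beta-(imidazol-1-ylthiocarbonyloxy)-18-(tert-butyldimethylsilyloxy)-14,15-dinorlabd-8(17)-en-13-one
Conditions: 1,1'-thiocarbonyldiimidazole (3 equiv), DMAP, 1,2-dichloroethane, reflux
Reagents that add atoms: 1,1'-thiocarbonyldiimidazole, S=C(n1ccnc1)n1ccnc1
Why: This is the first half of the Barton–McCombie deoxygenation, a base-free thioacylation that works on hindered equatorial 3beta-alcohols next to a quaternary C4 and leaves the ketone, alkene and silyl ether untouched.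

Step 6
Reactants: 8 C3 imidazolyl thiocarbamate
Product: 9 18-(tert-butyldimethylsilyloxy)-14,15-dinorlabd-8(17)-en-13-one
Conditions: Bu3SnH (2 equiv), AIBN (0.2 equiv), toluene, 110 °C
Reagents that add atoms: none
Why: This is the second half of the Barton–McCombie deoxygenation, in which the stannyl radical adds to C=S, the C3–O bond fragments to a secondary C3 radical and Bu3SnH quenches it faster than it can reach the remote alkene or ketone, so that C3 stops being a stereocentre and C4, C5, C9 and C10 are unaffected.

Step 7
Reactants: 9 3-deoxy bicyclic ketone; 10 triethyl phosphonoacetate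
Product: 11 ethyl 18-(tert-butyldimethylsilyloxy)labda-8(17),13E-dien-15-oate
Conditions: 10 (3 equiv), NaH (2.8 equiv), THF, 0 °C to reflux
Reagents that add atoms: triethyl phosphonoacetate (10), CCOC(=O)CP(=O)(OCC)OCC
Why: Horner–Wadsworth–Emmons olefination of the unhindered methyl ketone under equilibrating conditions should favour the E enoate, with the ester trans to the longer C12 chain, and the minor Z isomer is removed by chromatography here or after step 8.

Step 8
Reactants: 11 E enoate
Product: 12 18-(tert-butyldimethylsilyloxy)labda-8(17),13E-dien-15-ol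
Conditions: iBu2AlH (2.5 equiv), CH2Cl2, −78 °C; aq. potassium sodium tartrate
Reagents that add atoms: none
Why: iBu2AlH reduces the enoate in 1,2 fashion to the allylic alcohol at low temperature, without conjugate reduction or loss of the E geometry, and both the silyl ether and the exocyclic alkene are inert.

Step 9
Reactants: 12 C15 allylic alcohol
Product: 13 18-(tert-butyldimethylsilyloxy)labda-8(17),13E-dien-15-yl acetate
Conditions: Ac2O, pyridine, DMAP (cat.), CH2Cl2, 0 °C to rt
Reagents that add atoms: acetic anhydride, CC(=O)OC(C)=O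
Why: DMAP-catalysed acetylation of the only free hydroxyl installs the C15 acetate of the target under conditions that cause no allylic transposition.

Step 10
Reactants: 13 silyl ether acetate
Product: 14 18-hydroxylabda-8(17),13E-dien-15-yl acetate
Conditions: HF·pyridine, pyridine, THF, 0 °C to rt
Reagents that add atoms: none
Why: Pyridine-buffered fluoride desilylation cleaves the neopentyl primary TBS ether and is neither basic enough to remove the allylic acetate nor acidic enough to move the C8=C17 alkene.

Step 11
Reactants: 14 C18 primary alcohol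
Product: 15 18-oxolabda-8(17),13E-dien-15-yl acetate
Conditions: Dess–Martin periodinane, NaHCO3, CH2Cl2, 0 °C to rt
Reagents that add atoms: none
Why: The buffered Dess–Martin oxidation converts hindered neopentyl alcohols to aldehydes under near-neutral conditions, and the aldehyde carbon sits on quaternary C4, so nothing can epimerise.

Step 12
Reactants: 15 C18 aldehyde
Product: 16 15-acetoxylabda-8(17),13E-dien-18-oic acid (target CNP0190226.3)
Conditions: NaClO2, NaH2PO4, 2-methyl-2-butene (large excess), t-BuOH/H2O, rt
Reagents that add atoms: sodium chlorite, [Na+].[O-]Cl=O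
Why: The Pinnick oxidation takes the hindered aldehyde to the acid at mildly acidic pH, which the acetate tolerates, and the excess 2-methyl-2-butene intercepts the hypochlorous acid before it can reach the two alkenes of the substrate.

## Compound list

All bicyclic compounds belong to the normal labdane series: H5 alpha, C10 methyl beta, H9 alpha, C19 methyl beta-axial, C18 alpha-equatorial.

1 | (5E,9E)-farnesylacetone | CC(C)=CCC/C(C)=C/CC/C(C)=C/CCC(C)=O | starting material
2 | (2E,6E,10E)-2,6,10-trimethyl-14-oxopentadeca-2,6,10-trienal | O=C/C(C)=C/CC/C(C)=C/CC/C(C)=C/CCC(C)=O | intermediate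
3 | (5E,9E,13E)-15-hydroxy-6,10,14-trimethylpentadeca-5,9,13-trien-2-one | OC/C(C)=C/CC/C(C)=C/CC/C(C)=C/CCC(C)=O | intermediate
4 | (5E,9E)-12-[(2S,3S)-3-(hydroxymethyl)-3-methyloxiran-2-yl]-6,10-dimethyldodeca-5,9-dien-2-one | OC[C@]1(C)O[C@H]1CC/C(C)=C/CC/C(C)=C/CCC(C)=O | intermediate
5 | (5E,9E)-12-[(2S,3S)-3-(tert-butyldimethylsilyloxymethyl)-3-methyloxiran-2-yl]-6,10-dimethyldodeca-5,9-dien-2-one | CC(C)(C)[Si](C)(C)OC[C@]1(C)O[C@H]1CC/C(C)=C/CC/C(C)=C/CCC(C)=O | intermediate
6 | 3beta-(trimethylsilyloxy)-18-(tert-butyldimethylsilyloxy)-14,15-dinorlabd-8(17)-en-13-one | C=C1CC[C@@H]2[C@](C)(CC[C@H](O[Si](C)(C)C)[C@@]2(C)CO[Si](C)(C)C(C)(C)C)[C@H]1CCC(C)=O | intermediate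
7 | 3beta-hydroxy-18-(tert-butyldimethylsilyloxy)-14,15-dinorlabd-8(17)-en-13-one | C=C1CC[C@@H]2[C@](C)(CC[C@H](O)[C@@]2(C)CO[Si](C)(C)C(C)(C)C)[C@H]1CCC(C)=O | intermediate
8 | 3beta-(imidazol-1-ylthiocarbonyloxy)-18-(tert-butyldimethylsilyloxy)-14,15-dinorlabd-8(17)-en-13-one | C=C1CC[C@@H]2[C@](C)(CC[C@H](OC(=S)n3ccnc3)[C@@]2(C)CO[Si](C)(C)C(C)(C)C)[C@H]1CCC(C)=O | intermediate
9 | 18-(tert-butyldimethylsilyloxy)-14,15-dinorlabd-8(17)-en-13-one | C=C1CC[C@@H]2[C@](C)(CCC[C@@]2(C)CO[Si](C)(C)C(C)(C)C)[C@H]1CCC(C)=O | intermediate
10 | triethyl phosphonoacetate | CCOC(=O)CP(=O)(OCC)OCC | starting material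
11 | ethyl 18-(tert-butyldimethylsilyloxy)labda-8(17),13E-dien-15-oate | C=C1CC[C@@H]2[C@](C)(CCC[C@@]2(C)CO[Si](C)(C)C(C)(C)C)[C@H]1CC/C(C)=C/C(=O)OCC | intermediate
12 | 18-(tert-butyldimethylsilyloxy)labda-8(17),13E-dien-15-ol | C=C1CC[C@@H]2[C@](C)(CCC[C@@]2(C)CO[Si](C)(C)C(C)(C)C)[C@H]1CC/C(C)=C/CO | intermediate
13 | 18-(tert-butyldimethylsilyloxy)labda-8(17),13E-dien-15-yl acetate | C=C1CC[C@@H]2[C@](C)(CCC[C@@]2(C)CO[Si](C)(C)C(C)(C)C)[C@H]1CC/C(C)=C/COC(C)=O | intermediate
14 | 18-hydroxylabda-8(17),13E-dien-15-yl acetate | C=C1CC[C@@H]2[C@](C)(CCC[C@@]2(C)CO)[C@H]1CC/C(C)=C/COC(C)=O | intermediate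
15 | 18-oxolabda-8(17),13E-dien-15-yl acetate | C=C1CC[C@@H]2[C@](C)(CCC[C@@]2(C)C=O)[C@H]1CC/C(C)=C/COC(C)=O | intermediate
16 | 15-acetoxylabda-8(17),13E-dien-18-oic acid, (4R,5R,9S,10R), CNP0190226.3 | C=C1CC[C@@H]2[C@](C)(CCC[C@@]2(C)C(=O)O)[C@H]1CC/C(C)=C/COC(C)=O | target

Total step count: 12. Longest linear sequence: 12 steps (1 to 16).

## Steps most likely to fail

**First risk, step 4.** Three processes may go wrong.
- Facial control at the planar C4 radical may be incomplete, since methyl and silyloxymethyl differ little in effective size.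
- The cascade may terminate early, after ring A.
- The C8 radical may add to the ketone carbonyl.

The fallback sets out from 5 and replaces the radical cascade by a polar one.
- MeAlCl2 (2 equiv) in CH2Cl2 at −78 °C activates the epoxide, and the C5=C10 alkene attacks C4 from the back in concert with C–O cleavage. C4 is then fixed by the E geometry of the epoxide (silyloxymethyl equatorial, methyl axial) and not by a conformational bias.
- Ring B closes in the same chair-chair fold. The ketone oxygen catches the C8 cation on its alpha face, and loss of a proton should give the tricyclic enol ether 3beta-hydroxy-18-(tert-butyldimethylsilyloxy)-8alpha,13-epoxy-14,15-dinorlabd-12-ene F1.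
- Dilute oxalic acid in aqueous THF hydrolyses the enol ether to 3beta,8alpha-dihydroxy-18-(tert-butyldimethylsilyloxy)-14,15-dinorlabdan-13-one F2.
- Thiocarbonyldiimidazole acylates only the secondary C3 hydroxyl, giving the C3 imidazolyl thiocarbamate F3.
- Bu3SnH/AIBN removes this group, giving 8alpha-hydroxy-18-(tert-butyldimethylsilyloxy)-14,15-dinorlabdan-13-one F4.
- SOCl2 in pyridine at low temperature dehydrates the equatorial tertiary alcohol, whose only antiperiplanar hydrogens lie on C17, and the route is rejoined at 9.

**Second risk, step 1.** Site selectivity among the three trisubstituted alkenes may be poor, over-oxidation may occur, and conversion may be low. The fallback sets out from 1 and builds the E-oxidised terminus by cleavage and olefination instead of C–H oxidation.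
- NBS in aqueous THF at 0 °C forms the terminal bromohydrin (5E,9E)-13-bromo-14-hydroxy-6,10,14-trimethylpentadeca-5,9-dien-2-one F5.
- K2CO3 in methanol closes it to the racemic terminal epoxide (5E,9E)-13,14-epoxy-6,10,14-trimethylpentadeca-5,9-dien-2-one F6.
- H5IO6 in THF/ether cleaves the epoxide to (4E,8E)-4,8-dimethyl-12-oxotrideca-4,8-dienal F7.
- An E-selective Wittig reaction with 2-(triphenylphosphoranylidene)propanal in hot toluene reacts at the aldehyde and not at the ketone. It comes back to the route at enal 2, which the NaBH(OAc)3 stage of step 1 takes on to 3.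

**Third risk, step 7.** E/Z selectivity may be poor, because the two alkyl groups of the methyl ketone differ little in size, and competing enolisation may slow the reaction. The fallback sets out from 9 and sets the alkene geometry by syn carbometalation instead of olefination.
- LiN(iPr)2 at −78 °C followed by ClP(O)(OEt)2 gives the kinetic enol phosphate diethyl 18-(tert-butyldimethylsilyloxy)-14,15-dinorlabda-8(17),13(16)-dien-13-yl phosphate F8.
- More LiN(iPr)2 eliminates phosphate to give the terminal alkyne 18-(tert-butyldimethylsilyloxy)-14,15-dinorlabd-8(17)-en-13(16)-yne F9.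
- Negishi carboalumination (Me3Al, Cp2ZrCl2, CH2Cl2), then n-BuLi and paraformaldehyde, delivers the E allylic alcohol directly. The route is rejoined at 12.

## Further compounds

F1 | step 4 | 3beta-hydroxy-18-(tert-butyldimethylsilyloxy)-8alpha,13-epoxy-14,15-dinorlabd-12-ene | CC1=CC[C@H]2[C@](C)(O1)CC[C@@H]3[C@]2(C)CC[C@H](O)[C@@]3(C)CO[Si](C)(C)C(C)(C)C
F2 | step 4 | 3beta,8alpha-dihydroxy-18-(tert-butyldimethylsilyloxy)-14,15-dinorlabdan-13-one | CC(=O)CC[C@H]1[C@](C)(O)CC[C@@H]2[C@]1(C)CC[C@H](O)[C@@]2(C)CO[Si](C)(C)C(C)(C)C
F3 | step 4 | 8alpha-hydroxy-3beta-(imidazol-1-ylthiocarbonyloxy)-18-(tert-butyldimethylsilyloxy)-14,15-dinorlabdan-13-one | CC(=O)CC[C@H]1[C@](C)(O)CC[C@@H]2[C@]1(C)CC[C@H](OC(=S)n3ccnc3)[C@@]2(C)CO[Si](C)(C)C(C)(C)C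
F4 | step 4 | 8alpha-hydroxy-18-(tert-butyldimethylsilyloxy)-14,15-dinorlabdan-13-one | CC(=O)CC[C@H]1[C@](C)(O)CC[C@@H]2[C@]1(C)CCC[C@@]2(C)CO[Si](C)(C)C(C)(C)C
F5 | step 1 | (5E,9E)-13-bromo-14-hydroxy-6,10,14-trimethylpentadeca-5,9-dien-2-one (racemic) | CC(C)(O)C(Br)CC/C(C)=C/CC/C(C)=C/CCC(C)=O
F6 | step 1 | (5E,9E)-13,14-epoxy-6,10,14-trimethylpentadeca-5,9-dien-2-one (racemic) | CC1(C)OC1CC/C(C)=C/CC/C(C)=C/CCC(C)=O
F7 | step 1 | (4E,8E)-4,8-dimethyl-12-oxotrideca-4,8-dienal | O=CCC/C(C)=C/CC/C(C)=C/CCC(C)=O
F8 | step 7 | diethyl 18-(tert-butyldimethylsilyloxy)-14,15-dinorlabda-8(17),13(16)-dien-13-yl phosphate | C=C1CC[C@@H]2[C@](C)(CCC[C@@]2(C)CO[Si](C)(C)C(C)(C)C)[C@H]1CCC(=C)OP(=O)(OCC)OCC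
F9 | step 7 | 18-(tert-butyldimethylsilyloxy)-14,15-dinorlabd-8(17)-en-13(16)-yne | C=C1CC[C@@H]2[C@](C)(CCC[C@@]2(C)CO[Si](C)(C)C(C)(C)C)[C@H]1CCC#C
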